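**Plan**
1. Numbering: seven-membered ring C10(=O)–C9(CH3, side chain C11–C12)–C8(H, CH3)–C7–C6–C5(OH)–C1(H). Cyclopentane C1–C2–C3(H, OH)–C4(CH3)2–C5. C12 carries the butenolide (C13–C16).
2. Enabling feature: the run C10(=O)–C1–C5(O)–C6 at the fusion of the two rings. With a carbonyl written at C7 it becomes a 1,5-diketone oxygenated at C5. That is the imprint of a [2+2]/retro-aldol sequence between the C1=C7 enol bond of a cyclopentane-1,3-dione ring (C10, C1, C7, C8, C9) and a C5=C6 enol ether.
3. Retrosynthetic cuts, in order: C12–C13; C7 carbonyl restored; C1–C5 and C6–C7 cut while C1–C7 is rejoined; C1–C2; C9–C11 and C8–CH3.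
4. Forward order: the dione ring is built from 2-methylcyclopentenone, and the C2–C6 chain from (S)-pantolactone is attached at C1. One photochemical/hydrogenolytic operation then closes the cyclopentane and widens the dione ring to the seven-membered ring. C7 is deoxygenated and the butenolide is joined last.
5. Stereochemistry: C8 comes from asymmetric conjugate methylation, C9 from enolate allylation anti to the C8 methyl, and C3 from (S)-pantolactone. C5 comes from the methyl-shielded enone face acting together with the C3-substituted tether, and C1 from ketonisation anti to the C5 silyloxy group. Any minor enantiomer of the dione becomes a separable diastereomer after union with the enantiopure aldehyde.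

Key step: step 18

Assumption: C1 is enolisable in the target itself, so the trans fusion drawn (C1–H anti to C5–O, C5–OH able to hydrogen-bond to C10=O) is taken as the more stable C1 epimer; in step 1 the ligand antipode is the one that gives (3R)-3.
Abbreviations: TBS = tert-butyldimethylsilyl, TBSO = its oxy group, TMS = trimethylsilyl, Cbz = benzyloxycarbonyl, DMP = Dess–Martin periodinane. "Route numbering" is the numbering of line 1.

**Step 1**
Reactants: 1 2-methylcyclopent-2-en-1-one
Product: 3 {[(3R)-2,3-dimethylcyclopent-1-en-1-yl]oxy}trimethylsilane, via dimethylaluminium enolate 2 (not isolated)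
Conditions: AlMe3, Cu(OTf)2 (2 mol%), BINOL-derived phosphoramidite (4 mol%), Et2O, −30 °C; then TMSOTf, −30 to 0 °C
Reagents that add atoms: trimethylaluminium C[Al](C)C; trimethylsilyl triflate C[Si](C)(C)OS(=O)(=O)C(F)(F)F
Why: Copper-catalysed asymmetric conjugate addition of a trialkylaluminium to an α-substituted cyclopentenone sets C8 through the chiral ligand, and O-silylation freezes the regiodefined tetrasubstituted enolate.

**Step 2**
Reactants: 3 {[(3R)-2,3-dimethylcyclopent-1-en-1-yl]oxy}trimethylsilane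
Product: 5 (2S,3R)-2-allyl-2,3-dimethylcyclopentan-1-one, via lithium enolate 4 (not isolated)
Conditions: MeLi, THF, 0 °C; then allyl bromide, DMPU, −78 to −20 °C
Reagents that add atoms: allyl bromide C=CCBr
Why: MeLi releases the regiodefined lithium enolate, and its alkylation takes place on the face opposite the C8 methyl group, which sets C9 with the two methyl groups cis.

**Step 3**
Reactants: 5 (2S,3R)-2-allyl-2,3-dimethylcyclopentan-1-one
Product: 7 (2S,3R)-2-(2-hydroxyethyl)-2,3-dimethylcyclopentan-1-one, via keto aldehyde 6 (not isolated)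
Conditions: O3, CH2Cl2/MeOH, −78 °C; Me2S; then NaBH4, −78 °C
Reagents that add atoms: ozone [O-][O+]=O
Why: Ozonolysis of the terminal alkene is followed by low-temperature borohydride reduction, which takes the unhindered aldehyde and leaves the ketone beside quaternary C9 untouched.

**Step 4**
Reactants: 7 (2S,3R)-2-(2-hydroxyethyl)-2,3-dimethylcyclopentan-1-one
Product: 8 (2S,3R)-2-[2-(TBSO)ethyl]-2,3-dimethylcyclopentan-1-one
Conditions: TBSCl, imidazole, DMF, rt
Reagents that add atoms: tert-butyldimethylsilyl chloride CC(C)(C)[Si](C)(C)Cl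
Why: Standard silylation of a primary alcohol, which also draws any lactol tautomer of 7 into the open ketone form.

**Step 5**
Reactants: 8 (2S,3R)-2-[2-(TBSO)ethyl]-2,3-dimethylcyclopentan-1-one
Product: 10 (4R,5S)-5-[2-(TBSO)ethyl]-4,5-dimethylcyclopent-2-en-1-one, via trimethylsilyl enol ether 9 (not isolated)
Conditions: TMSOTf, Et3N, CH2Cl2, 0 °C; then Pd(OAc)2, MeCN, rt
Reagents that add atoms: none
Why: Saegusa–Ito dehydrogenation: the ketone can enolise only toward C1 because C9 is quaternary, and divalent palladium turns the enol silane into the C1=C7 enone.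

**Step 6**
Reactants: 10 (4R,5S)-5-[2-(TBSO)ethyl]-4,5-dimethylcyclopent-2-en-1-one
Product: 11 (1R,3S,4S,5R)-3-[2-(TBSO)ethyl]-3,4-dimethyl-6-oxabicyclo[3.1.0]hexan-2-one
Conditions: 30% H2O2, NaOH (cat.), MeOH, 0 °C
Reagents that add atoms: hydrogen peroxide OO
Why: Weitz–Scheffer nucleophilic epoxidation, in which hydroperoxide adds to C7 anti to the neighbouring C8 methyl group; both new centres are erased in the next step.

**Step 7**
Reactants: 11 (1R,3S,4S,5R)-3-[2-(TBSO)ethyl]-3,4-dimethyl-6-oxabicyclo[3.1.0]hexan-2-one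
Product: 12 (4S,5S)-4-[2-(TBSO)ethyl]-4,5-dimethylcyclopentane-1,3-dione
Conditions: Pd(PPh3)4 (5 mol%), dppe (5 mol%), toluene, 80 °C
Reagents that add atoms: none
Why: Isomerisation of an α,β-epoxy ketone to the β-diketone by zerovalent palladium is a known neutral process and should leave C8, now α to a carbonyl, unchanged.

**Step 8**
Reactants: 13 (S)-pantolactone
Product: 14 (3S)-3-(TBSO)-4,4-dimethyldihydrofuran-2(3H)-one
Conditions: TBSCl, imidazole, DMF, rt
Reagents that add atoms: tert-butyldimethylsilyl chloride CC(C)(C)[Si](C)(C)Cl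
Why: Silylation of the secondary lactone alcohol; the C3 centre is taken unchanged from the chiral pool.

**Step 9**
Reactants: 14 (3S)-3-(TBSO)-4,4-dimethyldihydrofuran-2(3H)-one
Product: 15 (3S)-3-(TBSO)-4,4-dimethyltetrahydrofuran-2-ol (anomer mixture)
Conditions: i-Bu2AlH, CH2Cl2, −78 °C; Rochelle salt work-up
Reagents that add atoms: none
Why: Partial reduction of a lactone stops at the tetrahedral aluminium lactolate at low temperature.

**Step 10**
Reactants: 15 (3S)-3-(TBSO)-4,4-dimethyltetrahydrofuran-2-ol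
Product: 16 (3R)-3-(TBSO)-2,2-dimethylpent-4-en-1-ol
Conditions: MePPh3Br, n-BuLi, THF, 0 °C
Reagents that add atoms: methyltriphenylphosphonium bromide C[P+](c1ccccc1)(c1ccccc1)c1ccccc1.[Br-]
Why: Wittig methylenation of the open hydroxy aldehyde tautomer masks C2 as a vinyl group, and the lithium counter-ion and a cold quench are chosen to hold back 1,5-silyl migration.

**Step 11**
Reactants: 16 (3R)-3-(TBSO)-2,2-dimethylpent-4-en-1-ol
Product: 17 (3R)-3-(TBSO)-2,2-dimethylpent-4-enal
Conditions: DMP, CH2Cl2, rt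
Reagents that add atoms: none
Why: Dess–Martin oxidation of a neopentyl primary alcohol gives an aldehyde without α-hydrogen, which cannot epimerise or eliminate.

**Step 12**
Reactants: 17 (3R)-3-(TBSO)-2,2-dimethylpent-4-enal
Product: 18 (4R)-4-(TBSO)-3,3-dimethylhex-5-en-2-ol (epimers at C2 of the chain)
Conditions: MeMgBr, Et2O, −78 °C
Reagents that add atoms: methylmagnesium bromide C[Mg]Br
Why: Grignard addition to the non-enolisable aldehyde brings in C6, and the new carbinol centre disappears in the next step.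

**Step 13**
Reactants: 18 (4R)-4-(TBSO)-3,3-dimethylhex-5-en-2-ol
Product: 19 (4R)-4-(TBSO)-3,3-dimethylhex-5-en-2-one
Conditions: DMP, CH2Cl2, rt
Reagents that add atoms: none
Why: Dess–Martin oxidation of the hindered secondary alcohol gives the C5 methyl ketone under neutral conditions.

**Step 14**
Reactants: 19 (4R)-4-(TBSO)-3,3-dimethylhex-5-en-2-one
Product: 20 (2S)-2-(TBSO)-3,3-dimethyl-4-oxopentanal
Conditions: O3, CH2Cl2, −78 °C; Me2S
Reagents that add atoms: ozone [O-][O+]=O
Why: Ozonolysis unmasks C2 as the aldehyde under neutral conditions that do not touch the α-silyloxy centre C3.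

**Step 15**
Reactants: 12 (4S,5S)-4-[2-(TBSO)ethyl]-4,5-dimethylcyclopentane-1,3-dione; 20 (2S)-2-(TBSO)-3,3-dimethyl-4-oxopentanal
Product: 22 (4S,5S)-2-[(2R)-2-(TBSO)-3,3-dimethyl-4-oxopentyl]-4-[2-(TBSO)ethyl]-4,5-dimethylcyclopentane-1,3-dione (enolised), via alkylidene dione 21 (not isolated)
Conditions: L-proline (20 mol%), Hantzsch ester, CH2Cl2, rt
Reagents that add atoms: none
Why: Three-component reductive alkylation (proline-catalysed Knoevenagel condensation, then Hantzsch ester transfer hydrogenation) gives clean C-alkylation of the 1,3-dione at C1, which a halide alkylation would not.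

**Step 16**
Reactants: 22 the 2-alkylated dione
Product: 23 benzyl (4S,5S)-2-[(2R)-2-(TBSO)-3,3-dimethyl-4-oxopentyl]-4-[2-(TBSO)ethyl]-4,5-dimethyl-3-oxocyclopent-1-en-1-yl carbonate (carbonate on the C7 oxygen)
Conditions: CbzCl, pyridine, CH2Cl2, 0 °C
Reagents that add atoms: benzyl chloroformate O=C(Cl)OCc1ccccc1
Why: O-acylation of the dione enolate should favour the oxygen on C7, next to tertiary C8, over the oxygen on C10 next to quaternary C9, and the minor regioisomer can be separated and hydrolysed back to 22.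

**Step 17**
Reactants: 23 the C7 enol benzyl carbonate
Product: 24 benzyl (4S,5S)-2-[(2R)-2,4-bis(TBSO)-3,3-dimethylpent-4-en-1-yl]-4-[2-(TBSO)ethyl]-4,5-dimethyl-3-oxocyclopent-1-en-1-yl carbonate
Conditions: TBSOTf, Et3N, CH2Cl2, −78 to 0 °C
Reagents that add atoms: tert-butyldimethylsilyl triflate CC(C)(C)[Si](C)(C)OS(=O)(=O)C(F)(F)F
Why: Soft enolisation (silyl triflate/amine) of the methyl ketone can remove only a C6 proton because C4 is quaternary, and the carbonate has no enolisable hydrogen.

**Step 18**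
Reactants: 24 the enol carbonate carrying the tethered C5=C6 silyl enol ether
Product: 27 trans-fused (1R,3R,5R,8S,9S)-3,5-bis(TBSO)-9-[2-(TBSO)ethyl]-4,4,8,9-tetramethylperhydroazulene-7,10-dione (route numbering), via cyclobutane photoadduct 25 (not isolated), via cyclobutanol 26 (not isolated)
Conditions: hν (medium-pressure Hg lamp, Pyrex, λ > 300 nm), degassed cyclohexane (5 mM), 10 °C; solvent exchange; then H2 (1 atm), Pd/C, EtOAc, rt
Reagents that add atoms: none
Why: Excitation of the β-acyloxy enone and intersystem crossing give a triplet that bonds C1 to C5 and, after spin inversion of the 1,4-biradical, C7 to C6 to form cyclobutane 25; hydrogenolysis of the benzyl carbonate with loss of CO2 then bares the C7 hydroxyl of 26, a strained β-hydroxy ketone that opens by retro-aldol cleavage of C1–C7 and ketonises at C1. The closest known reaction type is the intramolecular de Mayo reaction of 2-(pent-4-enyl)cyclopentane-1,3-dione enol esters and carbonates, which gives hydroazulenediones in the same way. The cyclopentane closes in the 5-exo sense of a 1,6-diene (rule of five, straight adduct), the transient four-membered ring closes by C6–C7 biradical recombination, and the seven-membered ring is not cyclised end to end but arises by two-carbon expansion when the bond shared by the four- and five-membered rings breaks. C5 is controlled by the enone face: the C8 methyl group next to C7 (backed by the cis C9 methyl group) blocks one face, and on the open face the tether can fold as an envelope with the C3 silyloxy group pseudo-equatorial and anti to the C5 oxygen, so ring and tether call for the same C5 configuration, while C1 is set on ketonisation by protonation anti to the bulky C5 silyloxy group and, being enolisable, can settle to the trans-fused epimer. The step needs C6 to bond to C7 and not to C10, which the carbonate secures by fixing the enol double bond as C1=C7, and it needs the cyclobutane to open at C1–C7 and not at C1–C5, which the orthogonal pair (benzyl carbonate on the C7 oxygen, TBS on the C5 oxygen) secures because only the C7 oxygen is set free. Quaternary C4 guarantees that the enol ether is C5=C6, and neutral hydrogenolysis avoids base that could epimerise C8 or expel the C5 silyloxy group.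

**Step 19**
Reactants: 27 the hydroazulene-7,10-dione
Product: 28 C7 tosylhydrazone of 27
Conditions: TsNHNH2, PPTS (cat.), molecular sieves, THF, 45 °C
Reagents that add atoms: p-toluenesulfonyl hydrazide Cc1ccc(cc1)S(=O)(=O)NN
Why: Hydrazone condensation separates the two ketones on steric grounds, since C7 lies between a CH2 and a CH whereas C10 lies between quaternary C9 and the ring-fusion carbon C1.

**Step 20**
Reactants: 28 C7 tosylhydrazone of 27
Product: 30 (1R,3R,5R,8R,9S)-3,5-bis(TBSO)-9-[2-(TBSO)ethyl]-4,4,8,9-tetramethylperhydroazulen-10-one (route numbering), via N-boryl tosylhydrazine 29 (not isolated)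
Conditions: catecholborane, CHCl3, −10 °C; then NaOAc·3H2O, reflux
Reagents that add atoms: none
Why: Caglioti-type deoxygenation: hydride adds to C=N and acetate-induced loss of sulfinate and dinitrogen leaves CH2 at C7, with no carbanion that could expel the C5 silyloxy group.

**Step 21**
Reactants: 30 the tris-TBS hydroazulen-10-one
Product: 31 (1R,3R,5R,8R,9S)-3,5-bis(TBSO)-9-(2-hydroxyethyl)-4,4,8,9-tetramethylperhydroazulen-10-one (route numbering)
Conditions: HF·pyridine, pyridine, THF, 0 °C
Reagents that add atoms: none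
Why: Steric differentiation of silyl ethers: buffered HF·pyridine cleaves the primary ether well before the neopentyl secondary and the tertiary ones.

**Step 22**
Reactants: 31 the primary alcohol
Product: 32 (1R,3R,5R,8R,9S)-3,5-bis(TBSO)-9-(2-iodoethyl)-4,4,8,9-tetramethylperhydroazulen-10-one (route numbering)
Conditions: I2, PPh3, imidazole, CH2Cl2, 0 °C to rt
Reagents that add atoms: iodine [I][I]
Why: Appel-type iodination of a primary alcohol runs under nearly neutral conditions that spare the β-silyloxy ketone.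

**Step 23**
Reactants: 32 the primary iodide; 33 4-bromofuran-2(5H)-one
Product: 35 3,5-bis-O-TBS ether of the target, via alkylzinc iodide 34 (not isolated)
Conditions: Zn dust (activated), LiCl, THF, 40 °C; then 33, PdCl2(dppf) (5 mol%), THF, 40 °C
Reagents that add atoms: none
Why: Direct zinc insertion into the primary iodide tolerates the hindered ketone, and Negishi coupling of the alkylzinc iodide with the β-bromo butenolide forms C12–C13 without base.

**Step 24**
Reactants: 35 3,5-bis-O-TBS ether of the target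
Product: 36 CNP0077405.2, (1R,3R,5R,8R,9S)-3,5-dihydroxy-4,4,8,9-tetramethyl-9-[2-(5-oxo-2,5-dihydrofuran-3-yl)ethyl]perhydroazulen-10-one (route numbering)
Conditions: 48% aq. HF, MeCN, 0 °C to rt
Reagents that add atoms: none
Why: Acidic fluoride removes both remaining silyl ethers without the base that would invite retro-aldol or E1cB loss of the C5 hydroxyl, and C1 keeps the configuration in which C5–OH can hydrogen-bond to C10=O.

**Compound list**
1 | 2-methylcyclopent-2-en-1-one | CC1=CCCC1=O | starting material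
2 | dimethylaluminium (3R)-2,3-dimethylcyclopent-1-en-1-olate | C[C@@H]1CCC(O[Al](C)C)=C1C | intermediate
3 | {[(3R)-2,3-dimethylcyclopent-1-en-1-yl]oxy}trimethylsilane | C[C@@H]1CCC(O[Si](C)(C)C)=C1C | intermediate
4 | lithium (3R)-2,3-dimethylcyclopent-1-en-1-olate | C[C@@H]1CCC([O-])=C1C.[Li+] | intermediate
5 | (2S,3R)-2-allyl-2,3-dimethylcyclopentan-1-one | C[C@@H]1CCC(=O)[C@@]1(C)CC=C | intermediate
6 | 2-[(1S,2R)-1,2-dimethyl-5-oxocyclopentyl]acetaldehyde | C[C@@H]1CCC(=O)[C@@]1(C)CC=O | intermediate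
7 | (2S,3R)-2-(2-hydroxyethyl)-2,3-dimethylcyclopentan-1-one | C[C@@H]1CCC(=O)[C@@]1(C)CCO | intermediate
8 | (2S,3R)-2-[2-(TBSO)ethyl]-2,3-dimethylcyclopentan-1-one | C[C@@H]1CCC(=O)[C@@]1(C)CCO[Si](C)(C)C(C)(C)C | intermediate
9 | {[(4R,5S)-5-[2-(TBSO)ethyl]-4,5-dimethylcyclopent-1-en-1-yl]oxy}trimethylsilane | C[C@@H]1CC=C(O[Si](C)(C)C)[C@@]1(C)CCO[Si](C)(C)C(C)(C)C | intermediate
10 | (4R,5S)-5-[2-(TBSO)ethyl]-4,5-dimethylcyclopent-2-en-1-one | C[C@@H]1C=CC(=O)[C@@]1(C)CCO[Si](C)(C)C(C)(C)C | intermediate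
11 | (1R,3S,4S,5R)-3-[2-(TBSO)ethyl]-3,4-dimethyl-6-oxabicyclo[3.1.0]hexan-2-one | C[C@@H]1[C@H]2O[C@H]2C(=O)[C@@]1(C)CCO[Si](C)(C)C(C)(C)C | intermediate
12 | (4S,5S)-4-[2-(TBSO)ethyl]-4,5-dimethylcyclopentane-1,3-dione | C[C@@H]1C(=O)CC(=O)[C@@]1(C)CCO[Si](C)(C)C(C)(C)C | intermediate
13 | (S)-pantolactone | O[C@@H]1C(=O)OCC1(C)C | starting material
14 | (3S)-3-(TBSO)-4,4-dimethyldihydrofuran-2(3H)-one | CC(C)(C)[Si](C)(C)O[C@@H]1C(=O)OCC1(C)C | intermediate
15 | (3S)-3-(TBSO)-4,4-dimethyltetrahydrofuran-2-ol, anomer mixture | CC(C)(C)[Si](C)(C)O[C@@H]1C(O)OCC1(C)C | intermediate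
16 | (3R)-3-(TBSO)-2,2-dimethylpent-4-en-1-ol | C=C[C@@H](O[Si](C)(C)C(C)(C)C)C(C)(C)CO | intermediate
17 | (3R)-3-(TBSO)-2,2-dimethylpent-4-enal | C=C[C@@H](O[Si](C)(C)C(C)(C)C)C(C)(C)C=O | intermediate
18 | (4R)-4-(TBSO)-3,3-dimethylhex-5-en-2-ol, carbinol epimers | C=C[C@@H](O[Si](C)(C)C(C)(C)C)C(C)(C)C(C)O | intermediate
19 | (4R)-4-(TBSO)-3,3-dimethylhex-5-en-2-one | C=C[C@@H](O[Si](C)(C)C(C)(C)C)C(C)(C)C(C)=O | intermediate
20 | (2S)-2-(TBSO)-3,3-dimethyl-4-oxopentanal | O=C[C@@H](O[Si](C)(C)C(C)(C)C)C(C)(C)C(C)=O | intermediate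
21 | 2-alkylidene dione (C1=C2, Knoevenagel product of 12 and 20, alkene geometry open) | C[C@@H]1C(=O)C(=C[C@@H](O[Si](C)(C)C(C)(C)C)C(C)(C)C(C)=O)C(=O)[C@@]1(C)CCO[Si](C)(C)C(C)(C)C | intermediate
22 | (4S,5S)-2-[(2R)-2-(TBSO)-3,3-dimethyl-4-oxopentyl]-4-[2-(TBSO)ethyl]-4,5-dimethylcyclopentane-1,3-dione, drawn as the C7 enol | C[C@@H]1C(O)=C(C[C@@H](O[Si](C)(C)C(C)(C)C)C(C)(C)C(C)=O)C(=O)[C@@]1(C)CCO[Si](C)(C)C(C)(C)C | intermediate
23 | C7 enol benzyl carbonate of 22 | C[C@@H]1C(OC(=O)OCc2ccccc2)=C(C[C@@H](O[Si](C)(C)C(C)(C)C)C(C)(C)C(C)=O)C(=O)[C@@]1(C)CCO[Si](C)(C)C(C)(C)C | intermediate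
24 | C7 enol benzyl carbonate with tethered C5=C6 TBS enol ether (3R,8S,9S, route numbering) | C[C@@H]1C(OC(=O)OCc2ccccc2)=C(C[C@@H](O[Si](C)(C)C(C)(C)C)C(C)(C)C(O[Si](C)(C)C(C)(C)C)=C)C(=O)[C@@]1(C)CCO[Si](C)(C)C(C)(C)C | intermediate
25 | tricyclic photoadduct, cyclobutane C1–C5–C6–C7, both fusions cis (1S,3R,5S,7S,8S,9S, route numbering) | C[C@@H]1[C@@]3(OC(=O)OCc4ccccc4)C[C@@]2(O[Si](C)(C)C(C)(C)C)[C@@]3(C[C@@H](O[Si](C)(C)C(C)(C)C)C2(C)C)C(=O)[C@@]1(C)CCO[Si](C)(C)C(C)(C)C | intermediate
26 | C7 cyclobutanol from 25 | C[C@@H]1[C@@]3(O)C[C@@]2(O[Si](C)(C)C(C)(C)C)[C@@]3(C[C@@H](O[Si](C)(C)C(C)(C)C)C2(C)C)C(=O)[C@@]1(C)CCO[Si](C)(C)C(C)(C)C | intermediate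
27 | trans-fused (1R,3R,5R,8S,9S)-3,5-bis(TBSO)-9-[2-(TBSO)ethyl]-4,4,8,9-tetramethylperhydroazulene-7,10-dione (route numbering) | C[C@@H]1C(=O)C[C@@]2(O[Si](C)(C)C(C)(C)C)[C@@H](C[C@@H](O[Si](C)(C)C(C)(C)C)C2(C)C)C(=O)[C@@]1(C)CCO[Si](C)(C)C(C)(C)C | intermediate
28 | C7 tosylhydrazone of 27 | C[C@@H]1C(=NNS(=O)(=O)c3ccc(C)cc3)C[C@@]2(O[Si](C)(C)C(C)(C)C)[C@@H](C[C@@H](O[Si](C)(C)C(C)(C)C)C2(C)C)C(=O)[C@@]1(C)CCO[Si](C)(C)C(C)(C)C | intermediate
29 | C7 N-(benzodioxaborolyl)-N'-tosylhydrazine | C[C@@H]1C(N(NS(=O)(=O)c3ccc(C)cc3)B3Oc4ccccc4O3)C[C@@]2(O[Si](C)(C)C(C)(C)C)[C@@H](C[C@@H](O[Si](C)(C)C(C)(C)C)C2(C)C)C(=O)[C@@]1(C)CCO[Si](C)(C)C(C)(C)C | intermediate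
30 | (1R,3R,5R,8R,9S)-3,5-bis(TBSO)-9-[2-(TBSO)ethyl]-4,4,8,9-tetramethylperhydroazulen-10-one (route numbering) | C[C@@H]1CC[C@@]2(O[Si](C)(C)C(C)(C)C)[C@@H](C[C@@H](O[Si](C)(C)C(C)(C)C)C2(C)C)C(=O)[C@@]1(C)CCO[Si](C)(C)C(C)(C)C | intermediate
31 | 9-(2-hydroxyethyl) analogue of 30 | C[C@@H]1CC[C@@]2(O[Si](C)(C)C(C)(C)C)[C@@H](C[C@@H](O[Si](C)(C)C(C)(C)C)C2(C)C)C(=O)[C@@]1(C)CCO | intermediate
32 | 9-(2-iodoethyl) analogue of 30 | C[C@@H]1CC[C@@]2(O[Si](C)(C)C(C)(C)C)[C@@H](C[C@@H](O[Si](C)(C)C(C)(C)C)C2(C)C)C(=O)[C@@]1(C)CCI | intermediate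
33 | 4-bromofuran-2(5H)-one | BrC1=CC(=O)OC1 | starting material
34 | alkylzinc iodide from 32 | C[C@@H]1CC[C@@]2(O[Si](C)(C)C(C)(C)C)[C@@H](C[C@@H](O[Si](C)(C)C(C)(C)C)C2(C)C)C(=O)[C@@]1(C)CC[Zn]I | intermediate
35 | 3,5-bis-O-TBS ether of the target | C[C@@H]1CC[C@@]2(O[Si](C)(C)C(C)(C)C)[C@@H](C[C@@H](O[Si](C)(C)C(C)(C)C)C2(C)C)C(=O)[C@@]1(C)CCC1=CC(=O)OC1 | intermediate
36 | CNP0077405.2 (1R,3R,5R,8R,9S, route numbering) | C[C@@H]1CC[C@@]2(O)[C@@H](C[C@@H](O)C2(C)C)C(=O)[C@@]1(C)CCC1=CC(=O)OC1 | target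

**Step count.** Total: 24 steps. Longest linear sequence: 17 steps, either steps 1–7 or steps 8–14, followed by steps 15–24.

**The three steps most likely to fail**

**Step 18.**
- What may go wrong: the excited enone may close onto C6 first (1,6-closure, crossed adduct). The biradical may revert, because C1–C5 joins two fully substituted carbons next to quaternary C4. The carbonate acyl group may shift to C1. Face selectivity may be poor if the C9 side arm and the C5 silyloxy group crowd the open face.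
- Fallback: the locked enol carbonate and its separate trigger are given up in favour of the classical free-enol mode. No acyl group can then migrate, the C7 oxygen carries no bulk, regiocontrol rests on the hindrance at C10, and the cyclobutanol opens as it forms.
- Route: it sets out from 22. Excess TBSOTf/Et3N gives the tetrasilylated bis(enol ether) F1. Brief K2CO3/MeOH at −20 °C cleaves only the vinylogous silyl ester to give the free enol F2, which is used at once. Irradiation near 350 nm in cyclohexane should give 26 and, by spontaneous retro-aldol opening, come back to the route at 27.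

**Step 15.**
- What may go wrong: condensation at the neopentyl-like α-silyloxy aldehyde may be slow. That lets the 1,4-keto aldehyde undergo intramolecular aldol condensation (C6 onto C2) or lets C3 erode through the proline enamine.
- Fallback: C5 is kept at the alcohol level, so the aldehyde is stored as a lactol and no ketone is present during the union.
- Route: it sets out from 18 (and 12). Ozonolysis of 18 (O3; Me2S) gives the lactol F3. Reductive alkylation of 12 with F3 (proline, Hantzsch ester) gives the hydroxy dione F4. CbzCl/pyridine acylates the acidic enol rather than the hindered carbinol to give the hydroxy enol carbonate F5. DMP oxidation comes back to the route at 23.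

**Step 19.**
- What may go wrong: hydrazone formation at C7 may be sluggish. C8 may epimerise through the ene-hydrazine tautomer. The C5 silyloxy group may be lost by vinylogous elimination.
- Fallback: radical deoxygenation (Barton–McCombie) replaces the hydrazone chemistry.
- Route: it sets out from 27. NaBH4 in MeOH at −20 °C reduces only the C7 ketone to the C7 alcohol F6. 1,1'-Thiocarbonyldiimidazole with DMAP in toluene at 80 °C gives the imidazolylthiocarbonate F7. Bu3SnH/AIBN in toluene at 90 °C comes back to the route at 30.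

**Further compounds**
F1 | step 18 | C7 O-TBS vinylogous silyl ester with C5=C6 TBS enol ether | C[C@@H]1C(O[Si](C)(C)C(C)(C)C)=C(C[C@@H](O[Si](C)(C)C(C)(C)C)C(C)(C)C(O[Si](C)(C)C(C)(C)C)=C)C(=O)[C@@]1(C)CCO[Si](C)(C)C(C)(C)C
F2 | step 18 | free C7 enol with C5=C6 TBS enol ether | C[C@@H]1C(O)=C(C[C@@H](O[Si](C)(C)C(C)(C)C)C(C)(C)C(O[Si](C)(C)C(C)(C)C)=C)C(=O)[C@@]1(C)CCO[Si](C)(C)C(C)(C)C
F3 | step 15 | (3S)-3-(TBSO)-4,4,5-trimethyltetrahydrofuran-2-ol, epimer mixture at C2 and C5 of the ring | CC1OC(O)[C@@H](O[Si](C)(C)C(C)(C)C)C1(C)C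
F4 | step 15 | 2-[(2R)-2-(TBSO)-4-hydroxy-3,3-dimethylpentyl] analogue of 22 | C[C@@H]1C(O)=C(C[C@@H](O[Si](C)(C)C(C)(C)C)C(C)(C)C(C)O)C(=O)[C@@]1(C)CCO[Si](C)(C)C(C)(C)C
F5 | step 15 | C7 enol benzyl carbonate of F4 | C[C@@H]1C(OC(=O)OCc2ccccc2)=C(C[C@@H](O[Si](C)(C)C(C)(C)C)C(C)(C)C(C)O)C(=O)[C@@]1(C)CCO[Si](C)(C)C(C)(C)C
F6 | step 19 | C7 alcohol from 27, C7 epimers | C[C@@H]1C(O)C[C@@]2(O[Si](C)(C)C(C)(C)C)[C@@H](C[C@@H](O[Si](C)(C)C(C)(C)C)C2(C)C)C(=O)[C@@]1(C)CCO[Si](C)(C)C(C)(C)C
F7 | step 19 | C7 O-(imidazol-1-ylthiocarbonyl) derivative of F6 | C[C@@H]1C(OC(=S)n3ccnc3)C[C@@]2(O[Si](C)(C)C(C)(C)C)[C@@H](C[C@@H](O[Si](C)(C)C(C)(C)C)C2(C)C)C(=O)[C@@]1(C)CCO[Si](C)(C)C(C)(C)C
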